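**Retrosynthetic overview**
1. Wittig cut at C11'=C12': the C40 target ⇒ (6R)-12'-apo-ε-caroten-12'-al (C25) + (2E,6E)-farnesyl ylide (C15), which brings in the complete 7',8'-dihydro-ψ end.
2. Wittig cut at C11=C12: C25 aldehyde ⇒ (R)-α-ionylideneethyl ylide (C15) + 2,7-dimethylocta-2,4,6-trienedial (C10).
3. C15 ylide ⇒ vinyl carbinol ⇒ (R)-α-ionone (C13) + vinyl Grignard reagent (C2).
4. Ring A is the only ring and is formed first: (R)-α-ionone ⇒ acyclic (3E,5E)-pseudoionone. The step is a catalytic enantioselective proton-initiated cyclisation. It repeats the ε-cyclase sequence (H+ to C2, C1–C6 bond, loss of H-4) and sets C6 as the ring closes.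

Assumption 1: technical pseudoionone (a 5E/5Z mixture) is fractionally distilled, and the (3E,5E) isomer is taken as commercial starting material 1.
Assumption 2: whichever catalyst enantiomer delivers the (R)-product is taken; the first run shows the sense, and either enantiomer can be made from the corresponding BINOL.

**Step 1**
Reactants: 1 (3E,5E)-pseudoionone
Product: 3 (R)-α-ionone [(3E)-4-[(1R)-2,6,6-trimethylcyclohex-2-en-1-yl]but-3-en-2-one], via monocyclic C5 cation 2 (not isolated)
Conditions: the enantiomer of imidodiphosphorimidate acid HN[P(=NSO2CF3)(O2C20H10Ar2)]2 (Ar = 3,5-(CF3)2C6H3, 5 mol%) that gives (R)-3, (CF3)3COH, 0 °C, 48 h, N2; short SiO2 plug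
Reagents that add atoms: none
Why: Proposed new method: with the carbonyl lone pairs occupied by the H-bond-donor solvent, the strong confined chiral acid protonates the only electron-rich alkene (the isolated Me2C=CH unit) at C2 (carotenoid numbering), the C1 cation is captured in a chair-like fold by C6 of the nearby 5,6-alkene while paired with the chiral anion so that one face of C6 is attacked and C6 is set as R, and the anion then removes the adjacent H-4 of cation 2 to give the kinetic ε-type (α) alkene instead of the conjugated β isomer; the racemic reaction is the classical H3PO4 cyclisation of pseudoionone to α-ionone, and the closest asymmetric reaction type is the imidodiphosphorimidate-catalysed proton-initiated polyene cyclisation of homofarnesol-type substrates in perfluorinated alcohols.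

**Step 2**
Reactants: 3 (R)-α-ionone; 4 vinylmagnesium bromide
Product: 6 (1E)-3-methyl-1-[(1R)-2,6,6-trimethylcyclohex-2-en-1-yl]penta-1,4-dien-3-ol (vinyl-α-ionol; C9 epimer mixture), via bromomagnesium alkoxide 5 (not isolated)
Conditions: 4 (1.3 equiv), THF, −20 °C to 0 °C; sat. aq NH4Cl
Reagents that add atoms: vinylmagnesium bromide 4, C=C[Mg]Br
Why: Grignard 1,2-addition: at low temperature the hard vinyl nucleophile attacks the enone carbonyl faster than it adds 1,4 or removes the γ-proton at C6, so C6 stays R, and the new C9 carbinol centre forms unselectively, which does not matter because it becomes sp2 in step 3.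

**Step 3**
Reactants: 6 vinyl-α-ionol; 7 triphenylphosphine hydrobromide; 8 (2E,4E,6E)-2,7-dimethylocta-2,4,6-trienedial
Product: 12 (6R)-12'-apo-ε-caroten-12'-al (all-E), via C15 phosphonium bromide 9 (not isolated), via C15 ylide 10 (not isolated), via 11Z aldehyde 11 (not isolated)
Conditions: 7 (1.0 equiv), MeOH, rt, 24 h; then 8 (2.0 equiv), CH2Cl2, NaOMe (1.05 equiv, slow addition), 0 °C to rt; then heptane, 80 °C, 2 h, dark, N2; SiO2, crystallisation
Reagents that add atoms: triphenylphosphine hydrobromide 7, [Br-].c1ccc(cc1)[PH+](c1ccccc1)c1ccccc1 (its atoms stay only in 9 and 10); 2,7-dimethylocta-2,4,6-trienedial 8, O=C/C(C)=C/C=C/C=C(C)/C=O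
Why: Acid-induced allylic (SN1'-type) phosphonium salt formation followed by a Wittig reaction: ionisation of 6 gives a pentadienyl cation that PPh3 traps at the unhindered terminus C11 to give mainly the 9E salt 9, ylide 10 olefinates one formyl group of 8 (excess 8 and the lower electrophilicity of the longer polyenal 12 hold back a second olefination), the hindered 11Z isomer 11 relaxes thermally to all-E 12, and no bond at C6 is touched.

**Step 4**
Reactants: 12 (6R)-12'-apo-ε-caroten-12'-al; 13 (2E,6E)-farnesyl bromide; 14 triphenylphosphine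
Product: 18 (6R)-7',8'-dihydro-ε,ψ-carotene [(6R)-α-zeacarotene; the target], via farnesylphosphonium bromide 15 (not isolated), via farnesylidene ylide 16 (not isolated), via 11'Z isomer 17 (not isolated)
Conditions: 13 + 14 (1.3 equiv each), THF, 40 °C, 12 h; NaN(SiMe3)2 (1.25 equiv), −78 °C to 0 °C; 12, −78 °C to rt; then heptane, reflux, 3 h, dark, N2; crystallisation
Reagents that add atoms: (2E,6E)-farnesyl bromide 13, CC(C)=CCC/C(C)=C/CC/C(C)=C/CBr; triphenylphosphine 14, c1ccc(cc1)P(c1ccccc1)c1ccccc1 (its atoms stay only in 15 and 16)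
Why: SN2 quaternisation followed by a Wittig reaction of the semistabilised allylic ylide 16, pre-formed so that 12 never meets free amide base and C6 is not epimerised, builds C11'=C12' as an E/Z mixture whose hindered 11'Z part 17 converts thermally into the all-E target that crystallises, and joining an apo-12'-carotenal to a farnesyl ylide is the established way to make zeacarotene-type 7',8'-dihydro ends.

**Compound list**
1 | (3E,5E)-pseudoionone (6,10-dimethylundeca-3,5,9-trien-2-one) | CC(=O)/C=C/C=C(C)/CCC=C(C)C | starting material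
2 | monocyclic tertiary C5 cation, ion pair with the catalyst anion, C6 configured as in 3 | CC(=O)/C=C/[C@H]1[C+](C)CCCC1(C)C | intermediate
3 | (R)-α-ionone | CC(=O)/C=C/[C@H]1C(C)=CCCC1(C)C | intermediate
4 | vinylmagnesium bromide | C=C[Mg]Br | starting material
5 | bromomagnesium alkoxide of 6 (C9 epimer mixture) | C=CC(C)(O[Mg]Br)/C=C/[C@H]1C(C)=CCCC1(C)C | intermediate
6 | (1E)-3-methyl-1-[(1R)-2,6,6-trimethylcyclohex-2-en-1-yl]penta-1,4-dien-3-ol (C9 epimer mixture) | C=CC(C)(O)/C=C/[C@H]1C(C)=CCCC1(C)C | intermediate
7 | triphenylphosphine hydrobromide | [Br-].c1ccc(cc1)[PH+](c1ccccc1)c1ccccc1 | starting material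
8 | (2E,4E,6E)-2,7-dimethylocta-2,4,6-trienedial | O=C/C(C)=C/C=C/C=C(C)/C=O | starting material
9 | [(2E,4E)-3-methyl-5-[(1R)-2,6,6-trimethylcyclohex-2-en-1-yl]penta-2,4-dienyl]triphenylphosphonium bromide | [Br-].c1ccccc1[P+](c1ccccc1)(c1ccccc1)C/C=C(C)/C=C/[C@H]1C(C)=CCCC1(C)C | intermediate
10 | corresponding C15 triphenylphosphorane (ylide) | c1ccccc1P(c1ccccc1)(c1ccccc1)=C/C=C(C)/C=C/[C@H]1C(C)=CCCC1(C)C | intermediate
11 | (6R,11Z)-12'-apo-ε-caroten-12'-al | O=C/C(C)=C/C=C/C=C(C)/C=C\C=C(C)\C=C\[C@H]1C(C)=CCCC1(C)C | intermediate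
12 | (6R)-12'-apo-ε-caroten-12'-al, all-E | O=C/C(C)=C/C=C/C=C(C)/C=C/C=C(C)/C=C/[C@H]1C(C)=CCCC1(C)C | intermediate
13 | (2E,6E)-farnesyl bromide | CC(C)=CCC/C(C)=C/CC/C(C)=C/CBr | starting material
14 | triphenylphosphine | c1ccc(cc1)P(c1ccccc1)c1ccccc1 | starting material
15 | (2E,6E)-farnesyltriphenylphosphonium bromide | [Br-].CC(C)=CCC/C(C)=C/CC/C(C)=C/C[P+](c1ccccc1)(c1ccccc1)c1ccccc1 | intermediate
16 | (2E,6E)-farnesylidenetriphenylphosphorane | CC(C)=CCC/C(C)=C/CC/C(C)=C/C=P(c1ccccc1)(c1ccccc1)c1ccccc1 | intermediate
17 | (6R,11'Z)-7',8'-dihydro-ε,ψ-carotene | CC(C)=CCC/C(C)=C/CC/C(C)=C/C=C\C(C)=C\C=C\C=C(C)\C=C\C=C(C)\C=C\[C@H]1C(C)=CCCC1(C)C | intermediate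
18 | (6R)-7',8'-dihydro-ε,ψ-carotene, all-E [(6R)-α-zeacarotene] | CC(C)=CCC/C(C)=C/CC/C(C)=C/C=C/C(C)=C/C=C/C=C(C)/C=C/C=C(C)/C=C/[C@H]1C(C)=CCCC1(C)C | target

**Total step count:** 4. **Longest linear sequence:** 4 (1 → 3 → 6 → 12 → 18).

**Steps most likely to fail**

**Step 1.** The ketone may tie up the acid. The enantiomeric excess or the α:β ratio may be too low, and 5E/5Z equilibration of 1 may erode selectivity. The fallback sets out from 1 and comes back at 3. Compound 1 is cyclised without chiral control in 85% H3PO4 at 30 °C, which is the same cationic ring closure, to give racemic α-ionone F1. The enantiomers are then separated by preparative supercritical-fluid chromatography (CO2/MeOH) on amylose tris(3,5-dimethylphenylcarbamate). (S)-α-Ionone F2 is set aside, and the (R)-enantiomer is 3.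

**Step 3.** The telescoped sequence cannot purge the 9Z salt, and the statistical mono-olefination spends the chiral fragment. The fallback inverts the order in which the fragments are joined. It sets out from 8 and comes back at 18.
- Ylide 16, made from 13 and 14 as in step 4, is added to excess 8. This gives the acyclic C25 aldehyde (2E,4E,6E,8E,10E,14E)-2,7,11,15,19-pentamethylicosa-2,4,6,8,10,14,18-heptaenal F3, so the statistical loss falls on the cheap achiral half.
- Salt 9 is prepared separately from 6 and 7, isolated and recrystallised to the pure 9E form.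
- Salt 9 is converted with NaOMe into ylide 10 and joined to F3. After the thermal equilibration of step 4 this gives 18 directly.

**Step 4.** The allylic ylide may give a poor E/Z ratio at C11'=C12', may scramble C9'=C10', or may act as a base on 12. The fallback replaces the phosphorane with a phosphonate carbanion. It sets out from 13 and comes back at 18.
- Compound 13 is heated with triethyl phosphite at 120 °C (Michaelis–Arbuzov reaction) to give diethyl (2E,6E)-farnesylphosphonate F4.
- F4 is deprotonated with potassium tert-butoxide in THF at −30 °C and condensed with 12 in a Horner–Wadsworth–Emmons reaction.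
- This reaction is inherently E-selective and leaves a water-soluble phosphate in place of triphenylphosphine oxide.

**Further compounds**
F1 | step 1 | racemic α-ionone | CC(=O)/C=C/C1C(C)=CCCC1(C)C
F2 | step 1 | (S)-α-ionone | CC(=O)/C=C/[C@@H]1C(C)=CCCC1(C)C
F3 | step 3 | (2E,4E,6E,8E,10E,14E)-2,7,11,15,19-pentamethylicosa-2,4,6,8,10,14,18-heptaenal | CC(C)=CCC/C(C)=C/CC/C(C)=C/C=C/C(C)=C/C=C/C=C(C)/C=O
F4 | step 4 | diethyl (2E,6E)-farnesylphosphonate | CC(C)=CCC/C(C)=C/CC/C(C)=C/CP(=O)(OCC)OCC
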